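**Retrosynthetic overview**
- Integracin D ⇐ global O‑debenzylation ⇐ sulfation of the one unmasked ring‑B phenol ⇐ Mitsunobu ester bond (with inversion) between a 2,4‑bis(benzyloxy)‑6‑alkylbenzoic acid already carrying the acetate and an (R)‑carbinol carrying a Bn/TIPS‑differentiated resorcinol.
- The acid ⇐ Vilsmeier formylation and Pinnick oxidation of a 5‑alkylresorcinol dibenzyl ether; both aryl–chain bonds ⇐ Sonogashira coupling of 5‑bromoresorcinol ethers with the two enantiomers of undec‑1‑en‑10‑yn‑4‑ol, then saturation of C≡C and C=C.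
- Key C–C bond (C3–C4 of each undecyl unit, which sets both stereocentres): Brown asymmetric carbonyl allylation of oct‑7‑ynal with (−)‑ or (+)‑Ipc2B‑allyl.
- No ring is built: both benzene rings come intact from 5‑bromoresorcinol; oct‑7‑ynal comes from 6‑bromohexan‑1‑ol and acetylide.

Assumption: the aryl sulfate half‑ester (22, 23) is drawn in the neutral O–SO3H form of the given SMILES; at the bench it is handled as its sodium salt and protonated only in the final cold ion exchange.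

**Step 1**
Reactants: 1 6‑bromohexan‑1‑ol
Product: 2 oct‑7‑yn‑1‑ol
Conditions: LiC≡CH·H2NCH2CH2NH2 (2.5 equiv), DMSO, 5 °C → rt; aq NH4Cl
Reagents that add atoms: lithium acetylide–ethylenediamine complex, [Li+].[C-]#C.NCCN
Why: SN2 alkylation of acetylide by an unhindered primary bromide in DMSO, where the first equivalent only deprotonates the OH and seven‑ring ether closure of the alkoxide is too slow to compete.

**Step 2**
Reactants: 2 oct‑7‑yn‑1‑ol
Product: 3 oct‑7‑ynal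
Conditions: PhI(OAc)2 (1.1 equiv), TEMPO (10 mol %), CH2Cl2, rt; used at once
Reagents that add atoms: none
Why: TEMPO/oxoammonium oxidation of a primary alcohol stops cleanly at the aldehyde and leaves the terminal alkyne untouched.

**Step 3**
Reactants: 3 oct‑7‑ynal
Product: 5 (4R)‑undec‑1‑en‑10‑yn‑4‑ol, via diisopinocampheylborinate ester 4 (not isolated)
Conditions: (−)‑Ipc2BOMe (1.25 equiv), allylMgBr (1.2 equiv), Et2O, 0 °C → rt, Mg salts filtered off; then 3, −100 → −78 °C; then 3 M NaOH, 30% H2O2, rt → 40 °C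
Reagents that add atoms: allylmagnesium bromide, C=CC[Mg]Br; (−)‑B‑methoxydiisopinocampheylborane, COB([C@@H]1C[C@@H]2C[C@H]([C@H]1C)C2(C)C)[C@@H]1C[C@@H]2C[C@H]([C@H]1C)C2(C)C (its boron and Ipc groups stay only in 4)
Why: Brown asymmetric allylboration (carbonyl allylation) through a chair Zimmerman–Traxler transition state, in which the (+)‑α‑pinene‑derived reagent delivers allyl to the Si face of the unbranched aldehyde and so sets the (4R) carbinol (about 95% ee salt‑free at low temperature) while forming the key C3–C4 bond.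

**Step 4**
Reactants: 3 oct‑7‑ynal
Product: 7 (4S)‑undec‑1‑en‑10‑yn‑4‑ol, via enantiomeric diisopinocampheylborinate ester 6 (not isolated)
Conditions: (+)‑Ipc2BOMe (1.25 equiv), allylMgBr (1.2 equiv), Et2O, 0 °C → rt, Mg salts filtered off; then 3, −100 → −78 °C; then 3 M NaOH, 30% H2O2, rt → 40 °C
Reagents that add atoms: allylmagnesium bromide, C=CC[Mg]Br; (+)‑B‑methoxydiisopinocampheylborane, COB([C@H]1C[C@H]2C[C@@H]([C@@H]1C)C2(C)C)[C@H]1C[C@H]2C[C@@H]([C@@H]1C)C2(C)C (its boron and Ipc groups stay only in 6)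
Why: the same Brown allylboration with the (−)‑α‑pinene‑derived reagent attacks the Re face and sets the (4S) carbinol needed for the half that will later be inverted.

**Step 5**
Reactants: 8 5‑bromobenzene‑1,3‑diol (5‑bromoresorcinol)
Product: 9 1,3‑bis(benzyloxy)‑5‑bromobenzene
Conditions: BnBr (2.4 equiv), K2CO3 (3 equiv), acetone, reflux
Reagents that add atoms: benzyl bromide, BrCc1ccccc1
Why: exhaustive Williamson O‑alkylation of both phenols with a reactive benzylic halide.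

**Step 6**
Reactants: 9 1,3‑bis(benzyloxy)‑5‑bromobenzene; 5 (4R)‑undec‑1‑en‑10‑yn‑4‑ol
Product: 10 (4R)‑11‑[3,5‑bis(benzyloxy)phenyl]undec‑1‑en‑10‑yn‑4‑ol
Conditions: Pd(PPh3)2Cl2 (5 mol %), CuI (10 mol %), Et3N/DMF (1:2), degassed, 80 °C
Reagents that add atoms: none
Why: Sonogashira coupling of the terminal alkyne with the aryl bromide tolerates the free alcohol and the unactivated terminal alkene and does not touch the stereocentre.

**Step 7**
Reactants: 10 (4R)‑11‑[3,5‑bis(benzyloxy)phenyl]undec‑1‑en‑10‑yn‑4‑ol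
Product: 11 (4S)‑11‑[3,5‑bis(benzyloxy)phenyl]undecan‑4‑ol
Conditions: H2 (1 atm), 5% Pt/C, EtOAc, rt, stopped when uptake ceases
Reagents that add atoms: none
Why: heterogeneous hydrogenation over platinum saturates C≡C and C=C but is a poor catalyst for O‑benzyl hydrogenolysis; the carbinol is unchanged in space and becomes (S) only because the CIP ranking of allyl versus propyl changes.

**Step 8**
Reactants: 11 (4S)‑11‑[3,5‑bis(benzyloxy)phenyl]undecan‑4‑ol
Product: 12 (4S)‑11‑[3,5‑bis(benzyloxy)phenyl]undecan‑4‑yl acetate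
Conditions: Ac2O (2 equiv), pyridine, DMAP (5 mol %), CH2Cl2, rt
Reagents that add atoms: acetic anhydride, CC(=O)OC(C)=O
Why: DMAP‑catalysed O‑acylation of the only free hydroxyl proceeds at oxygen with retention of configuration.

**Step 9**
Reactants: 12 (4S)‑11‑[3,5‑bis(benzyloxy)phenyl]undecan‑4‑yl acetate
Product: 14 6‑[(8S)‑8‑acetoxyundecyl]‑2,4‑bis(benzyloxy)benzaldehyde, via aryl iminium chloride 13 (not isolated)
Conditions: POCl3 (2 equiv), DMF, 0 → 65 °C; then aq NaOAc, rt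
Reagents that add atoms: N,N‑dimethylformamide, CN(C)C=O (formyl carbon); water, O (carbonyl oxygen); phosphoryl chloride, O=P(Cl)(Cl)Cl (chloride counter‑ion of 13 only)
Why: Vilsmeier–Haack formylation of the doubly activated ring occurs para to one benzyloxy group and ortho to the chain, not at the more hindered position between the two benzyloxy groups, and ester and benzyl ethers survive.

**Step 10**
Reactants: 14 6‑[(8S)‑8‑acetoxyundecyl]‑2,4‑bis(benzyloxy)benzaldehyde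
Product: 15 6‑[(8S)‑8‑acetoxyundecyl]‑2,4‑bis(benzyloxy)benzoic acid
Conditions: NaClO2 (3 equiv), NaH2PO4 (3 equiv), 2‑methyl‑2‑butene (20 equiv), t‑BuOH/THF/H2O, 0 °C → rt
Reagents that add atoms: sodium chlorite, [Na+].[O-]Cl=O
Why: Pinnick oxidation converts the hindered aryl aldehyde to the acid under buffered conditions, with the alkene scavenging HOCl so the electron‑rich ring is not chlorinated and the acetate is not hydrolysed.

**Step 11**
Reactants: 8 5‑bromobenzene‑1,3‑diol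
Product: 16 3‑(benzyloxy)‑5‑bromophenol
Conditions: BnBr (1.0 equiv, slow addition), K2CO3 (1.1 equiv), acetone, reflux; chromatography (8 and 9 recovered and reused)
Reagents that add atoms: benzyl bromide, BrCc1ccccc1
Why: statistical mono‑Williamson etherification of a symmetric diol is reproducible at about 40–45%, and both by‑products feed back into the route.

**Step 12**
Reactants: 16 3‑(benzyloxy)‑5‑bromophenol
Product: 17 [3‑(benzyloxy)‑5‑bromophenoxy]tri(propan‑2‑yl)silane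
Conditions: TIPSCl (1.2 equiv), imidazole (2.5 equiv), DMF, rt
Reagents that add atoms: triisopropylsilyl chloride, CC(C)[Si](Cl)(C(C)C)C(C)C
Why: imidazole‑mediated silylation gives a bulky aryl silyl ether that is orthogonal to benzyl and survives amine bases, hydrogenation and Mitsunobu conditions.

**Step 13**
Reactants: 17 [3‑(benzyloxy)‑5‑bromophenoxy]tri(propan‑2‑yl)silane; 7 (4S)‑undec‑1‑en‑10‑yn‑4‑ol
Product: 18 (4S)‑11‑[3‑(benzyloxy)‑5‑(triisopropylsilyloxy)phenyl]undec‑1‑en‑10‑yn‑4‑ol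
Conditions: Pd(PPh3)2Cl2 (5 mol %), CuI (10 mol %), Et3N/DMF (1:2), degassed, 80 °C
Reagents that add atoms: none
Why: Sonogashira coupling as in step 6, under which the aryl TIPS ether is stable to triethylamine.

**Step 14**
Reactants: 18 (4S)‑11‑[3‑(benzyloxy)‑5‑(triisopropylsilyloxy)phenyl]undec‑1‑en‑10‑yn‑4‑ol
Product: 19 (4R)‑11‑[3‑(benzyloxy)‑5‑(triisopropylsilyloxy)phenyl]undecan‑4‑ol
Conditions: H2 (1 atm), 5% Pt/C, EtOAc, rt
Reagents that add atoms: none
Why: platinum‑catalysed hydrogenation saturates alkyne and alkene with retention of the benzyl and silyl ethers, and the unchanged carbinol is now named (R).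

**Step 15**
Reactants: 15 6‑[(8S)‑8‑acetoxyundecyl]‑2,4‑bis(benzyloxy)benzoic acid; 19 (4R)‑11‑[3‑(benzyloxy)‑5‑(triisopropylsilyloxy)phenyl]undecan‑4‑ol
Product: 20 (4S)‑11‑[3‑(benzyloxy)‑5‑(triisopropylsilyloxy)phenyl]undecan‑4‑yl 6‑[(8S)‑8‑acetoxyundecyl]‑2,4‑bis(benzyloxy)benzoate
Conditions: PPh3 (1.5 equiv), DIAD (1.5 equiv), toluene, 0 °C → rt
Reagents that add atoms: none
Why: Mitsunobu esterification, in which the carboxylate displaces the alkoxyphosphonium in an SN2 step with clean inversion (4R → 4S), so the di‑ortho‑substituted acyl carbon is never attacked and the acetate is not exposed to base.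

**Step 16**
Reactants: 20 (the TIPS ether from step 15)
Product: 21 (4S)‑11‑[3‑(benzyloxy)‑5‑hydroxyphenyl]undecan‑4‑yl 6‑[(8S)‑8‑acetoxyundecyl]‑2,4‑bis(benzyloxy)benzoate
Conditions: TBAF (1.1 equiv), AcOH (1.2 equiv), THF, 0 °C
Reagents that add atoms: none
Why: fluoride‑mediated cleavage of the aryl Si–O bond, buffered with acetic acid so that neither ester is touched, frees the single phenol destined for sulfation.

**Step 17**
Reactants: 21 (the phenol from step 16)
Product: 22 (4S)‑11‑[3‑(benzyloxy)‑5‑(sulfooxy)phenyl]undecan‑4‑yl 6‑[(8S)‑8‑acetoxyundecyl]‑2,4‑bis(benzyloxy)benzoate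
Conditions: SO3·pyridine (4 equiv), pyridine, 45 °C; aq NaHCO3 work‑up, Sephadex LH‑20 (handled as Na salt)
Reagents that add atoms: sulfur trioxide–pyridine complex, [O-]S(=O)(=O)[n+]1ccccc1
Why: O‑sulfonation of the only free hydroxyl with SO3·pyridine gives the aryl sulfate monoester regiospecifically, because all other oxygens are benzylated or acylated.

**Step 18**
Reactants: 22 (the sulfate from step 17)
Product: 23 Integracin D, (4S)‑11‑[3‑hydroxy‑5‑(sulfooxy)phenyl]undecan‑4‑yl 6‑[(8S)‑8‑acetoxyundecyl]‑2,4‑dihydroxybenzoate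
Conditions: H2 (1 atm), 10% Pd/C, MeOH/EtOAc, trace NaHCO3, rt; filter; Dowex 50W (H+), MeOH/H2O, 0 °C; lyophilise
Reagents that add atoms: none
Why: catalytic hydrogenolysis removes the three aryl benzyl ethers under neutral conditions that leave the aryl sulfate, the acetate, the benzoate and both non‑benzylic stereocentres intact.

**Compound list**
1 | 6‑bromohexan‑1‑ol | OCCCCCCBr | starting material
2 | oct‑7‑yn‑1‑ol | OCCCCCCC#C | intermediate
3 | oct‑7‑ynal | O=CCCCCCC#C | intermediate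
4 | (4R)‑undec‑1‑en‑10‑yn‑4‑yl diisopinocampheylborinate [Ipc from (+)‑α‑pinene] | C=CC[C@H](OB([C@@H]1C[C@@H]2C[C@H]([C@H]1C)C2(C)C)[C@@H]1C[C@@H]2C[C@H]([C@H]1C)C2(C)C)CCCCCC#C | intermediate (not isolated)
5 | (4R)‑undec‑1‑en‑10‑yn‑4‑ol | C=CC[C@H](O)CCCCCC#C | intermediate
6 | (4S)‑undec‑1‑en‑10‑yn‑4‑yl diisopinocampheylborinate [Ipc from (−)‑α‑pinene] | C=CC[C@@H](OB([C@H]1C[C@H]2C[C@@H]([C@@H]1C)C2(C)C)[C@H]1C[C@H]2C[C@@H]([C@@H]1C)C2(C)C)CCCCCC#C | intermediate (not isolated)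
7 | (4S)‑undec‑1‑en‑10‑yn‑4‑ol | C=CC[C@@H](O)CCCCCC#C | intermediate
8 | 5‑bromobenzene‑1,3‑diol | Oc1cc(O)cc(Br)c1 | starting material
9 | 1,3‑bis(benzyloxy)‑5‑bromobenzene | Brc1cc(OCc2ccccc2)cc(OCc2ccccc2)c1 | intermediate
10 | (4R)‑11‑[3,5‑bis(benzyloxy)phenyl]undec‑1‑en‑10‑yn‑4‑ol | C=CC[C@H](O)CCCCCC#Cc1cc(OCc2ccccc2)cc(OCc2ccccc2)c1 | intermediate
11 | (4S)‑11‑[3,5‑bis(benzyloxy)phenyl]undecan‑4‑ol | CCC[C@H](O)CCCCCCCc1cc(OCc2ccccc2)cc(OCc2ccccc2)c1 | intermediate
12 | (4S)‑11‑[3,5‑bis(benzyloxy)phenyl]undecan‑4‑yl acetate | CCC[C@H](OC(C)=O)CCCCCCCc1cc(OCc2ccccc2)cc(OCc2ccccc2)c1 | intermediate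
13 | N‑{6‑[(8S)‑8‑acetoxyundecyl]‑2,4‑bis(benzyloxy)benzylidene}‑N‑methylmethanaminium chloride | CCC[C@H](OC(C)=O)CCCCCCCc1cc(OCc2ccccc2)cc(OCc2ccccc2)c1C=[N+](C)C.[Cl-] | intermediate (not isolated)
14 | 6‑[(8S)‑8‑acetoxyundecyl]‑2,4‑bis(benzyloxy)benzaldehyde | CCC[C@H](OC(C)=O)CCCCCCCc1cc(OCc2ccccc2)cc(OCc2ccccc2)c1C=O | intermediate
15 | 6‑[(8S)‑8‑acetoxyundecyl]‑2,4‑bis(benzyloxy)benzoic acid | CCC[C@H](OC(C)=O)CCCCCCCc1cc(OCc2ccccc2)cc(OCc2ccccc2)c1C(=O)O | intermediate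
16 | 3‑(benzyloxy)‑5‑bromophenol | Oc1cc(Br)cc(OCc2ccccc2)c1 | intermediate
17 | [3‑(benzyloxy)‑5‑bromophenoxy]tri(propan‑2‑yl)silane | CC(C)[Si](Oc1cc(Br)cc(OCc2ccccc2)c1)(C(C)C)C(C)C | intermediate
18 | (4S)‑11‑[3‑(benzyloxy)‑5‑(triisopropylsilyloxy)phenyl]undec‑1‑en‑10‑yn‑4‑ol | C=CC[C@@H](O)CCCCCC#Cc1cc(OCc2ccccc2)cc(O[Si](C(C)C)(C(C)C)C(C)C)c1 | intermediate
19 | (4R)‑11‑[3‑(benzyloxy)‑5‑(triisopropylsilyloxy)phenyl]undecan‑4‑ol | CCC[C@@H](O)CCCCCCCc1cc(OCc2ccccc2)cc(O[Si](C(C)C)(C(C)C)C(C)C)c1 | intermediate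
20 | (4S)‑11‑[3‑(benzyloxy)‑5‑(triisopropylsilyloxy)phenyl]undecan‑4‑yl 6‑[(8S)‑8‑acetoxyundecyl]‑2,4‑bis(benzyloxy)benzoate | CCC[C@H](OC(C)=O)CCCCCCCc1cc(OCc2ccccc2)cc(OCc2ccccc2)c1C(=O)O[C@@H](CCC)CCCCCCCc1cc(OCc2ccccc2)cc(O[Si](C(C)C)(C(C)C)C(C)C)c1 | intermediate
21 | (4S)‑11‑[3‑(benzyloxy)‑5‑hydroxyphenyl]undecan‑4‑yl 6‑[(8S)‑8‑acetoxyundecyl]‑2,4‑bis(benzyloxy)benzoate | CCC[C@H](OC(C)=O)CCCCCCCc1cc(OCc2ccccc2)cc(OCc2ccccc2)c1C(=O)O[C@@H](CCC)CCCCCCCc1cc(OCc2ccccc2)cc(O)c1 | intermediate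
22 | (4S)‑11‑[3‑(benzyloxy)‑5‑(sulfooxy)phenyl]undecan‑4‑yl 6‑[(8S)‑8‑acetoxyundecyl]‑2,4‑bis(benzyloxy)benzoate | CCC[C@H](OC(C)=O)CCCCCCCc1cc(OCc2ccccc2)cc(OCc2ccccc2)c1C(=O)O[C@@H](CCC)CCCCCCCc1cc(OCc2ccccc2)cc(OS(=O)(=O)O)c1 | intermediate
23 | Integracin D | CCC[C@@H](CCCCCCCc1cc(O)cc(O)c1C(=O)O[C@@H](CCC)CCCCCCCc1cc(O)cc(OS(=O)(=O)O)c1)OC(C)=O | target

**Summary**
Total step count: 18. Longest linear sequence: 12 steps (steps 1, 2, 3, 6, 7, 8, 9, 10, 15, 16, 17, 18).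

**Three steps most likely to fail**

Step 15 (Mitsunobu coupling of a di‑ortho‑substituted acid with a di‑n‑alkyl carbinol; elimination or sluggish conversion). The fallback sets out from alcohol 19 and separates activation from displacement. MsCl and Et3N in CH2Cl2 at 0 °C give, with retention, (4R)‑11‑[3‑(benzyloxy)‑5‑(triisopropylsilyloxy)phenyl]undecan‑4‑yl methanesulfonate F1. Acid 15 is converted in DMF with Cs2CO3 (0.55 equiv, no alcohol present so the acetate is safe) into caesium 6‑[(8S)‑8‑acetoxyundecyl]‑2,4‑bis(benzyloxy)benzoate F2. F2 displaces the mesylate of F1 at 50 °C in an SN2 reaction with inversion, and the sequence comes back to the route at ester 20.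

Step 9 (Vilsmeier formylation; regiochemistry and survival of the benzyl ethers in hot POCl3/DMF). The fallback sets out from alcohol 11 and installs the carboxyl by halogenation and metalation instead.
- NBS (1.0 equiv, MeCN, 0 °C) brominates para to a benzyloxy group and ortho to the chain to give (4S)‑11‑[3,5‑bis(benzyloxy)‑2‑bromophenyl]undecan‑4‑ol F3.
- n‑BuLi (2.2 equiv, THF, −78 °C) forms the alkoxide and then exchanges bromine for lithium to give lithium (4S)‑11‑[3,5‑bis(benzyloxy)‑2‑lithiophenyl]undecan‑4‑olate F4, which is not isolated.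
- CO2 followed by dilute HCl gives 2,4‑bis(benzyloxy)‑6‑[(8S)‑8‑hydroxyundecyl]benzoic acid F5.
- Ac2O/pyridine/DMAP acetylates the alcohol and transiently forms acetic 6‑[(8S)‑8‑acetoxyundecyl]‑2,4‑bis(benzyloxy)benzoic anhydride F6, which aqueous NaHCO3/THF hydrolyses at the unhindered acetyl carbonyl.
- The sequence comes back to the route at acid 15, bypassing steps 8–10.

Step 7 (saturation of enyne 10 without loss of aryl benzyl ethers; step 14 is the same operation). The fallback sets out from enyne 10 and gives up the selectivity on purpose. H2 over 10% Pd/C in EtOH reduces both π systems and cleaves both benzyl ethers to 5‑[(8S)‑8‑hydroxyundecyl]benzene‑1,3‑diol F7. Phenol‑selective Williamson benzylation (BnBr 2.2 equiv, K2CO3, acetone, reflux; the secondary alcohol is not alkylated under carbonate) then comes back to the route at alcohol 11.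

**Further compounds**
F1 | step 15 | (4R)‑11‑[3‑(benzyloxy)‑5‑(triisopropylsilyloxy)phenyl]undecan‑4‑yl methanesulfonate | CCC[C@@H](OS(C)(=O)=O)CCCCCCCc1cc(OCc2ccccc2)cc(O[Si](C(C)C)(C(C)C)C(C)C)c1
F2 | step 15 | caesium 6‑[(8S)‑8‑acetoxyundecyl]‑2,4‑bis(benzyloxy)benzoate | CCC[C@H](OC(C)=O)CCCCCCCc1cc(OCc2ccccc2)cc(OCc2ccccc2)c1C(=O)[O-].[Cs+]
F3 | step 9 | (4S)‑11‑[3,5‑bis(benzyloxy)‑2‑bromophenyl]undecan‑4‑ol | CCC[C@H](O)CCCCCCCc1cc(OCc2ccccc2)cc(OCc2ccccc2)c1Br
F4 | step 9 | lithium (4S)‑11‑[3,5‑bis(benzyloxy)‑2‑lithiophenyl]undecan‑4‑olate (not isolated) | CCC[C@H]([O-])CCCCCCCc1cc(OCc2ccccc2)cc(OCc2ccccc2)c1[Li].[Li+]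
F5 | step 9 | 2,4‑bis(benzyloxy)‑6‑[(8S)‑8‑hydroxyundecyl]benzoic acid | CCC[C@H](O)CCCCCCCc1cc(OCc2ccccc2)cc(OCc2ccccc2)c1C(=O)O
F6 | step 9 | acetic 6‑[(8S)‑8‑acetoxyundecyl]‑2,4‑bis(benzyloxy)benzoic anhydride (not isolated) | CCC[C@H](OC(C)=O)CCCCCCCc1cc(OCc2ccccc2)cc(OCc2ccccc2)c1C(=O)OC(C)=O
F7 | step 7 | 5‑[(8S)‑8‑hydroxyundecyl]benzene‑1,3‑diol | CCC[C@H](O)CCCCCCCc1cc(O)cc(O)c1
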